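The missing substrate of the birch run cannot all be double product: by 10.0 min it has lost 44.5% of its substrate and holds 36.4% of single product, and if the missing 8.10% were double product at two partner turnovers each, the bill would be 0.526 equivalents against 0.47 equiv charged.

- birch: substrate 0.10 M; partner 0.47 equiv; run made earlier
- flask: substrate 0.10 M; partner 0.950 equiv; time 4.0 h

- birch (time / min: single product / %, substrate / %): 10.0: 36.4, 55.5; 20.0: 36.0, 51.7; 30.0: 34.2, 49.7; 40.0: 32.4, 47.5; 50.0: 31.5, 46.4

(readings scatter by 0.5 percentage points)

- the numbers in the tables scatter with a standard deviation of 0.5 percentage points

- the moment within 4.0 h at which there is most single product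
- the amount of single product, in percent of the substrate charged, at that time
- the first time at which single product reaches 18%, in the same percent, in min

So count turnovers, one turnover being one partner used. You can price a turnover two ways. From the product side you get the return per turnover, r, which is the single product read at 10.0 min per equivalent of partner charged: 0.774. From the substrate side, substrate lost per equivalent charged gives 0.947.

The two part, and the substrate count is the one that cheats. The bill above shows that some substrate leaves at a lower partner cost, and the later readings agree: substrate falls on to 46.4% by 50.0 min while single product falls to 31.5%.

Now take r to the new flask, which has twice the partner. Held constant, r gives 73.6%. That is my own estimate, and I expect the flask to fall below it, because the last turnovers would meet more single product than substrate, 73.6% against 26.4%.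

The forecast stands lower than my estimate, with 54% at 0.15 h and 18% reached at 0.4 min: “Slow decay trims the peak to about 54%.”

The flask peaks at 59.7% at 0.239 h and first holds 18% at 0.580 min.

    substrate + partner → single product + by-product (k = 0.0690 L mol⁻¹ s⁻¹)
    partner + single product → double product + by-product (k = 0.0140 L mol⁻¹ s⁻¹)
    partner + double product → tris adduct + by-product (k = 0.110 L mol⁻¹ s⁻¹)
    partner + tris adduct → tetra adduct + by-product (k = 0.00170 L mol⁻¹ s⁻¹)
    single product → over-reaction product (k = 2.80 × 10⁻⁷ s⁻¹)
    substrate + single product → side product (k = 0.00200 L mol⁻¹ s⁻¹)

At that peak partner, the limiting reagent, is down to 3.90% of its charge, with 22.9% of the substrate still unreacted. The return in this flask is 0.629, less than the 0.774 read from the birch run. A neighbour flask with 1.60 equiv of partner reaches 65.2%, a return of 0.407.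

The data stem from a simulated flask for an exercise; scatter was added.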